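**Retrosynthetic overview**
- Plastochromenol-8 ⇐ (2R)-chromane-4,6-diol ⇐ (2R)-chroman-4-one: the C3=C4 alkene is carried as a C4 ketone and unveiled last by reduction and dehydration.
- The pyran ring, the only ring made, ⇐ an acyclic aryl sec-alkyl ether carrying an α-diazo ketone: the C2–C3 bond is formed by intramolecular 1,6 C–H insertion of a rhodium carbenoid, with retention at C2.
- Enabling feature: C2 is a fully substituted carbon on the ring oxygen O1, and O1 (on C8a) is ortho to C4a. A carbene on C3, α to a C4 carbonyl on C4a, therefore reaches the O1-activated tertiary C2–H through the six atoms C3–C4–C4a–C8a–O1–C2.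
- Aryl ether ⇐ Mitsunobu inversion of an (S)-methyl carbinol with a phenol made from 2,3-dimethylhydroquinone by C-acetylation and selective 5-O-pivaloylation.
- (S)-Carbinol ⇐ C43 methyl ketone ⇐ solanesol by excision of C1–C2 (epoxidation, periodate cleavage), reduction and lipase resolution.

Key step: step 9

Assumption: commercial solanesol is taken as the all-E nonaprenol, so all eight chain alkenes of the target are bought and not made.

**Step 1**
Reactants: 1 2,3-dimethylhydroquinone
Product: 2 1-(2,5-dihydroxy-3,4-dimethylphenyl)ethanone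
Conditions: AcOH, BF3·OEt2, 100 °C; aq. NaOAc work-up
Reagents that add atoms: acetic acid, CC(=O)O
Why: BF3-promoted Friedel–Crafts C-acetylation (Fries manifold) of the electron-rich hydroquinone should occur at one of the two equivalent free ring positions, and the chelated o-hydroxy ketone formed is deactivated toward a second acylation.

**Step 2**
Reactants: 2 1-(2,5-dihydroxy-3,4-dimethylphenyl)ethanone
Product: 3 5-acetyl-4-hydroxy-2,3-dimethylphenyl pivalate
Conditions: PivCl (1.05 equiv), pyridine, CH2Cl2, 0 °C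
Reagents that add atoms: pivaloyl chloride, CC(C)(C)C(Cl)=O
Why: The hydroxyl ortho to the acetyl group is tied up in an intramolecular hydrogen bond, so chemoselective esterification with the bulky acid chloride should take place at the free C5 hydroxyl only.

**Step 3**
Reactants: 4 solanesol (all-E nonaprenol)
Product: 5 racemic trans-2,3-epoxysolanesol
Conditions: VO(acac)2 (2 mol%), tBuOOH, toluene, 0 °C → rt
Reagents that add atoms: tert-butyl hydroperoxide, CC(C)(C)OO
Why: Hydroxyl-directed vanadium-catalysed epoxidation should deliver oxygen only to the allylic-alcohol alkene C2=C3 and leave the eight isolated trisubstituted alkenes untouched; the two new stereocentres are irrelevant because both are destroyed in step 4.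

**Step 4**
Reactants: 5 racemic trans-2,3-epoxysolanesol
Product: 7 all-E octaprenylacetone (C43 methyl ketone), via triol 6 (not isolated)
Conditions: H5IO6 (2.5 equiv), THF/H2O, 0 °C → rt
Reagents that add atoms: water, O (opens the epoxide at the tertiary carbon and ends as the ketone oxygen)
Why: Aqueous periodic acid should open the epoxide to the 1,2,3-triol and cleave both glycol C–C bonds (periodate glycol cleavage), excising C1 and C2 as formaldehyde and formic acid and leaving C3 as the methyl ketone without touching the isolated alkenes.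

**Step 5**
Reactants: 7 all-E octaprenylacetone
Product: 8 racemic octaprenyl-substituted butan-2-ol (C43 methyl carbinol)
Conditions: NaBH4, THF/MeOH, 0 °C
Reagents that add atoms: none
Why: Borohydride reduction is chemoselective for the ketone in the presence of isolated alkenes and gives the racemic methyl carbinol needed for resolution.

**Step 6**
Reactants: 8 racemic C43 methyl carbinol
Product: 9 (S)-C43 methyl carbinol
Conditions: immobilised Candida antarctica lipase B, vinyl acetate, hexane, 30 °C, run past half conversion; chromatography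
Reagents that add atoms: none
Why: In this lipase-catalysed kinetic resolution (irreversible transesterification) the enzyme acylates the (R)-enantiomer of methyl carbinols much faster, so the unreacted (S)-alcohol should be left enantiopure and is separated from the (R)-acetate.

**Step 7**
Reactants: 3 5-acetyl-4-hydroxy-2,3-dimethylphenyl pivalate and 9 (S)-C43 methyl carbinol
Product: 10 (R)-aryl sec-alkyl ether (2-alkoxy-acetophenone)
Conditions: PPh3, DIAD, THF (concentrated), sonication, 0 °C → rt
Reagents that add atoms: none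
Why: Mitsunobu etherification is an SN2 displacement of the oxyphosphonium by the phenoxide with clean inversion, so the (S)-carbinol should give the (R)-ether that carries the future C2 configuration; high concentration and sonication are the conditions suited to a doubly ortho-substituted phenol.

**Step 8**
Reactants: 10 (R)-aryl sec-alkyl ether
Product: 12 (R)-aryl ether α-diazo ketone, via trifluoroacetyl ketone 11 (not isolated)
Conditions: LiHMDS, THF, −78 °C; CF3CO2CH2CF3; aq. HCl work-up; then MsN3, Et3N, H2O, MeCN, rt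
Reagents that add atoms: methanesulfonyl azide, CS(=O)(=O)N=[N+]=[N-] (the two diazo nitrogens); 2,2,2-trifluoroethyl trifluoroacetate, O=C(OCC(F)(F)F)C(F)(F)F (trifluoroacetyl group of intermediate 11 only, lost again)
Why: In this detrifluoroacetylative diazo transfer, C-trifluoroacetylation of the kinetic enolate activates the methyl ketone and the sulfonyl azide then transfers N2 with loss of the trifluoroacetyl group; the non-nucleophilic base should leave the pivalate and the ether stereocentre untouched.

**Step 9**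
Reactants: 12 (R)-aryl ether α-diazo ketone
Product: 13 (2R)-6-pivaloyloxy-chroman-4-one
Conditions: Rh2(OAc)4 (1 mol%), CH2Cl2, slow addition of 12 at high dilution, rt → 40 °C
Reagents that add atoms: none
Why: Dirhodium tetraacetate extrudes N2 from 12 to give an electrophilic acyl rhodium carbenoid at C3, which inserts into the tertiary C2–H bond next to the ether oxygen through a concerted, asynchronous three-centre transition state with hydride-transfer character, so that the C2–C3 bond, the pyranone ring and the quaternary centre arise together. The closest known reaction type is the dirhodium-carboxylate-catalysed cyclisation of 2-alkoxyaryl α-diazo ketones to chroman-4-ones, together with ether-α C–H insertions of diazo ketones at stereogenic carbons that proceed with retention. The one ring formed, the dihydropyranone, is closed in a 1,6 C–H insertion mode (C3, C4, C4a, C8a, O1, C2); the normally preferred five-membered mode has no C–H to offer because its terminus is O1 itself. The new quaternary stereocentre C2 is controlled by the (R)-configured C–H carbon installed in steps 6 and 7, the insertion taking place with retention, so an achiral catalyst suffices. The step needs chemoselectivity for the C2–H bond over oxonium-ylide formation at O1, over insertion into the flanking CH3 and CH2 groups and over cyclopropanation of the eight chain alkenes; the doubly activated (tertiary and α-oxygen) C–H held ortho to the carbenoid by the benzene ring, the nine- or ten-membered ring that the nearest alkene would require, and slow addition at high dilution should secure it. The C4 carbonyl that stabilises the carbenoid is at the same time the latent C3=C4 alkene.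

**Step 10**
Reactants: 13 (2R)-6-pivaloyloxy-chroman-4-one
Product: 14 (2R)-chromane-4,6-diol (both C4 epimers)
Conditions: LiAlH4, THF, 0 °C → rt; aq. KNaC4H4O6 work-up
Reagents that add atoms: none
Why: Hydride reduction should convert the aryl ketone into the benzylic alcohol and cleave the aryl pivalate reductively in the same operation; reduction outruns enolisation, so a retro-oxa-Michael opening that could scramble C2 is avoided, and the uncontrolled C4 centre is lost in step 11.

**Step 11**
Reactants: 14 (2R)-chromane-4,6-diol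
Product: 15 plastochromenol-8
Conditions: pTsOH·H2O (2 mol%), toluene, 4 Å molecular sieves, 40 °C, argon, exclusion of light
Reagents that add atoms: none
Why: Acid-catalysed E1 dehydration proceeds through the benzylic C4 cation stabilised by the ortho ring oxygen, and because C2 is quaternary the alkene can only form between C3 and C4; the mild catalytic acid should leave the trisubstituted chain alkenes and the C2 configuration unchanged.

**Compound list**
1 | 2,3-dimethylbenzene-1,4-diol (2,3-dimethylhydroquinone) | Cc1c(O)ccc(O)c1C | starting material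
2 | 1-(2,5-dihydroxy-3,4-dimethylphenyl)ethan-1-one | CC(=O)c1cc(O)c(C)c(C)c1O | intermediate
3 | 5-acetyl-4-hydroxy-2,3-dimethylphenyl 2,2-dimethylpropanoate | CC(=O)c1cc(OC(=O)C(C)(C)C)c(C)c(C)c1O | intermediate
4 | solanesol, (2E,6E,10E,14E,18E,22E,26E,30E)-3,7,11,15,19,23,27,31,35-nonamethylhexatriaconta-2,6,10,14,18,22,26,30,34-nonaen-1-ol | CC(C)=CCC/C(C)=C/CC/C(C)=C/CC/C(C)=C/CC/C(C)=C/CC/C(C)=C/CC/C(C)=C/CC/C(C)=C/CC/C(C)=C/CO | starting material
5 | rac-[(2R,3R)-3-methyl-3-[(3E,7E,11E,15E,19E,23E,27E)-4,8,12,16,20,24,28,32-octamethyltritriaconta-3,7,11,15,19,23,27,31-octaen-1-yl]oxiran-2-yl]methanol (racemate, one enantiomer drawn) | CC(C)=CCC/C(C)=C/CC/C(C)=C/CC/C(C)=C/CC/C(C)=C/CC/C(C)=C/CC/C(C)=C/CC/C(C)=C/CC[C@@]1(C)O[C@@H]1CO | intermediate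
6 | rac-(2R,3S,6E,10E,14E,18E,22E,26E,30E)-3,7,11,15,19,23,27,31,35-nonamethylhexatriaconta-6,10,14,18,22,26,30,34-octaene-1,2,3-triol (racemate, one enantiomer drawn; not isolated) | CC(C)=CCC/C(C)=C/CC/C(C)=C/CC/C(C)=C/CC/C(C)=C/CC/C(C)=C/CC/C(C)=C/CC/C(C)=C/CC[C@](C)(O)[C@H](O)CO | intermediate
7 | (5E,9E,13E,17E,21E,25E,29E)-6,10,14,18,22,26,30,34-octamethylpentatriaconta-5,9,13,17,21,25,29,33-octaen-2-one (octaprenylacetone) | CC(C)=CCC/C(C)=C/CC/C(C)=C/CC/C(C)=C/CC/C(C)=C/CC/C(C)=C/CC/C(C)=C/CC/C(C)=C/CCC(C)=O | intermediate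
8 | rac-(5E,9E,13E,17E,21E,25E,29E)-6,10,14,18,22,26,30,34-octamethylpentatriaconta-5,9,13,17,21,25,29,33-octaen-2-ol (racemate) | CC(C)=CCC/C(C)=C/CC/C(C)=C/CC/C(C)=C/CC/C(C)=C/CC/C(C)=C/CC/C(C)=C/CC/C(C)=C/CCC(C)O | intermediate
9 | (2S,5E,9E,13E,17E,21E,25E,29E)-6,10,14,18,22,26,30,34-octamethylpentatriaconta-5,9,13,17,21,25,29,33-octaen-2-ol | CC(C)=CCC/C(C)=C/CC/C(C)=C/CC/C(C)=C/CC/C(C)=C/CC/C(C)=C/CC/C(C)=C/CC/C(C)=C/CC[C@H](C)O | intermediate
10 | 5-acetyl-2,3-dimethyl-4-{[(2R,5E,9E,13E,17E,21E,25E,29E)-6,10,14,18,22,26,30,34-octamethylpentatriaconta-5,9,13,17,21,25,29,33-octaen-2-yl]oxy}phenyl 2,2-dimethylpropanoate | CC(C)=CCC/C(C)=C/CC/C(C)=C/CC/C(C)=C/CC/C(C)=C/CC/C(C)=C/CC/C(C)=C/CC/C(C)=C/CC[C@@H](C)Oc1c(C)c(C)c(OC(=O)C(C)(C)C)cc1C(C)=O | intermediate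
11 | 2,3-dimethyl-4-{[(2R,5E,9E,13E,17E,21E,25E,29E)-6,10,14,18,22,26,30,34-octamethylpentatriaconta-5,9,13,17,21,25,29,33-octaen-2-yl]oxy}-5-(4,4,4-trifluoro-3-oxobutanoyl)phenyl 2,2-dimethylpropanoate (not isolated) | CC(C)=CCC/C(C)=C/CC/C(C)=C/CC/C(C)=C/CC/C(C)=C/CC/C(C)=C/CC/C(C)=C/CC/C(C)=C/CC[C@@H](C)Oc1c(C)c(C)c(OC(=O)C(C)(C)C)cc1C(=O)CC(=O)C(F)(F)F | intermediate
12 | 5-(2-diazoacetyl)-2,3-dimethyl-4-{[(2R,5E,9E,13E,17E,21E,25E,29E)-6,10,14,18,22,26,30,34-octamethylpentatriaconta-5,9,13,17,21,25,29,33-octaen-2-yl]oxy}phenyl 2,2-dimethylpropanoate | CC(C)=CCC/C(C)=C/CC/C(C)=C/CC/C(C)=C/CC/C(C)=C/CC/C(C)=C/CC/C(C)=C/CC/C(C)=C/CC[C@@H](C)Oc1c(C)c(C)c(OC(=O)C(C)(C)C)cc1C(=O)C=[N+]=[N-] | intermediate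
13 | (2R)-2,7,8-trimethyl-2-[(3E,7E,11E,15E,19E,23E,27E)-4,8,12,16,20,24,28,32-octamethyltritriaconta-3,7,11,15,19,23,27,31-octaen-1-yl]-4-oxo-3,4-dihydro-2H-chromen-6-yl 2,2-dimethylpropanoate | CC(C)=CCC/C(C)=C/CC/C(C)=C/CC/C(C)=C/CC/C(C)=C/CC/C(C)=C/CC/C(C)=C/CC/C(C)=C/CC[C@]1(C)CC(=O)c2cc(OC(=O)C(C)(C)C)c(C)c(C)c2O1 | intermediate
14 | (2R,4RS)-2,7,8-trimethyl-2-[(3E,7E,11E,15E,19E,23E,27E)-4,8,12,16,20,24,28,32-octamethyltritriaconta-3,7,11,15,19,23,27,31-octaen-1-yl]-3,4-dihydro-2H-chromene-4,6-diol (both C4 epimers) | CC(C)=CCC/C(C)=C/CC/C(C)=C/CC/C(C)=C/CC/C(C)=C/CC/C(C)=C/CC/C(C)=C/CC/C(C)=C/CC[C@]1(C)CC(O)c2cc(O)c(C)c(C)c2O1 | intermediate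
15 | plastochromenol-8, (2R)-2,7,8-trimethyl-2-[(3E,7E,11E,15E,19E,23E,27E)-4,8,12,16,20,24,28,32-octamethyltritriaconta-3,7,11,15,19,23,27,31-octaen-1-yl]-2H-chromen-6-ol | CC(C)=CCC/C(C)=C/CC/C(C)=C/CC/C(C)=C/CC/C(C)=C/CC/C(C)=C/CC/C(C)=C/CC/C(C)=C/CC[C@]1(C)C=Cc2cc(O)c(C)c(C)c2O1 | target

**Step count**
Total step count: 11. Longest linear sequence: 9 steps (solanesol 4 to target 15, steps 3 to 11).

**Steps most likely to fail**

Step 9 (carbenoid C–H insertion). The carbenoid may be diverted into oxonium-ylide formation at O1 followed by a shift or elimination of the sec-alkyl group, or into cyclopropanation of chain alkenes. The insertion may also become stepwise (hydride transfer, then C–C bond formation), with erosion of configuration at C2. Fallback: the ring would be built by a Kabbe condensation and the enantiomers separated. Setting out from acetophenone 2 and ketone 7, pyrrolidine in toluene at reflux with removal of water (enamine aldol condensation, then oxa-Michael closure) should give racemic 6-hydroxy-2,7,8-trimethyl-2-(C41 octaenyl)chroman-4-one F1. Preparative chromatography on a chiral stationary phase (amylose carbamate) would then furnish the (2R)-6-hydroxychroman-4-one F2. Reduction of F2 with LiAlH4 (THF, 0 °C) comes back to the route at diol 14.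

Step 7 (Mitsunobu etherification). The doubly ortho-substituted, hydrogen-bonded phenol may attack the oxyphosphonium too slowly, so that elimination of the carbinol or alkylation of the hydrazide takes over. Fallback: a Williamson etherification with an isolated sulfonate. Setting out from carbinol 9, MsCl and Et3N in CH2Cl2 at 0 °C should give the (S)-C43 methyl carbinol methanesulfonate F3. Displacement with phenol 3 (Cs2CO3, DMF, 50 °C) proceeds with inversion and comes back to the route at ether 10.

Step 11 (acid-catalysed dehydration). The acid may start proton-initiated cyclisation or double-bond migration in the polyene chain, the benzylic cation may be captured by a second electron-rich arene, and the free hydroquinone monoether may oxidise in air. Fallback: a cation-free elimination on the protected phenol. Setting out from chromanone 13, NaBH4 (THF/MeOH, 0 °C) should reduce only the ketone to the (2R)-4-hydroxychroman-6-yl pivalate F4. Burgess reagent (toluene, 50 °C) effects a syn-elimination to the (2R)-2H-chromen-6-yl pivalate F5. Cleavage of the pivalate with iBu2AlH (CH2Cl2, −78 °C) comes back to the route at target 15.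

**Further compounds**
F1 | step 9 | racemic 6-hydroxy-2,7,8-trimethyl-2-[(3E,7E,11E,15E,19E,23E,27E)-4,8,12,16,20,24,28,32-octamethyltritriaconta-3,7,11,15,19,23,27,31-octaen-1-yl]-2,3-dihydro-4H-chromen-4-one | CC(C)=CCC/C(C)=C/CC/C(C)=C/CC/C(C)=C/CC/C(C)=C/CC/C(C)=C/CC/C(C)=C/CC/C(C)=C/CCC1(C)CC(=O)c2cc(O)c(C)c(C)c2O1
F2 | step 9 | (2R)-6-hydroxy-2,7,8-trimethyl-2-[(3E,7E,11E,15E,19E,23E,27E)-4,8,12,16,20,24,28,32-octamethyltritriaconta-3,7,11,15,19,23,27,31-octaen-1-yl]-2,3-dihydro-4H-chromen-4-one | CC(C)=CCC/C(C)=C/CC/C(C)=C/CC/C(C)=C/CC/C(C)=C/CC/C(C)=C/CC/C(C)=C/CC/C(C)=C/CC[C@]1(C)CC(=O)c2cc(O)c(C)c(C)c2O1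
F3 | step 7 | (2S,5E,9E,13E,17E,21E,25E,29E)-6,10,14,18,22,26,30,34-octamethylpentatriaconta-5,9,13,17,21,25,29,33-octaen-2-yl methanesulfonate | CC(C)=CCC/C(C)=C/CC/C(C)=C/CC/C(C)=C/CC/C(C)=C/CC/C(C)=C/CC/C(C)=C/CC/C(C)=C/CC[C@H](C)OS(C)(=O)=O
F4 | step 11 | (2R,4RS)-4-hydroxy-2,7,8-trimethyl-2-[(3E,7E,11E,15E,19E,23E,27E)-4,8,12,16,20,24,28,32-octamethyltritriaconta-3,7,11,15,19,23,27,31-octaen-1-yl]-3,4-dihydro-2H-chromen-6-yl 2,2-dimethylpropanoate (both C4 epimers) | CC(C)=CCC/C(C)=C/CC/C(C)=C/CC/C(C)=C/CC/C(C)=C/CC/C(C)=C/CC/C(C)=C/CC/C(C)=C/CC[C@]1(C)CC(O)c2cc(OC(=O)C(C)(C)C)c(C)c(C)c2O1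
F5 | step 11 | (2R)-2,7,8-trimethyl-2-[(3E,7E,11E,15E,19E,23E,27E)-4,8,12,16,20,24,28,32-octamethyltritriaconta-3,7,11,15,19,23,27,31-octaen-1-yl]-2H-chromen-6-yl 2,2-dimethylpropanoate | CC(C)=CCC/C(C)=C/CC/C(C)=C/CC/C(C)=C/CC/C(C)=C/CC/C(C)=C/CC/C(C)=C/CC/C(C)=C/CC[C@]1(C)C=Cc2cc(OC(=O)C(C)(C)C)c(C)c(C)c2O1
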